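**Retrosynthetic overview** (oxolane numbering: O1, C2 aryl-bearing, C3 methyl-bearing, C4, C5; C7' is the exocyclic carbinol carbon)
1. The C7'–aryl bond is made last, by adding an aryl Grignard reagent to a C4 aldehyde (chelate/Felkin control sets C7'); the formyl group comes from a nitromethyl group (Nef reaction).
2. The C2–aryl bond comes from Friedel–Crafts arylation of a 2-hydroxyoxolane (lactol) with veratrole, trans to the C3 methyl group.
3. The lactol comes from propanal and (E)-3-nitroprop-2-en-1-ol in one organocatalytic domino step: enamine Michael addition makes C3–C4 with both stereocentres, then the C5 hydroxyl closes the ring onto the C2 aldehyde carbon (O1–C2 bond).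
4. Enabling feature: C2 carries ring oxygen O1 and an electron-rich veratryl ring that can enter as an arene nucleophile, so C2 can be an aldehyde carbon; O1 sits on the CH2 group C5, 1,4 to C2; C3 is then an aldehyde α-carbon and C4 the β-carbon of a nitroalkene whose nitro-bearing carbon becomes C7'.
5. Ring order: the oxolane is the only ring formed (step 3); both benzene rings are bought.

Key step: step 3

Remark: (3,4-dimethoxyphenyl)magnesium bromide (THF solution) and the (R)-diphenylprolinol silyl ether catalyst are treated as purchased materials.

**Step 1**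
Reactants: 1 (tert-butyldimethylsilyloxy)acetaldehyde; 2 nitromethane
Product: 4 (E)-tert-butyl(dimethyl)[(3-nitroprop-2-en-1-yl)oxy]silane, via nitroaldol 3 (not isolated)
Conditions: MeNO2 (5 equiv), Et3N (0.1 equiv), THF, 0 °C to rt; evaporate; MsCl, Et3N, CH2Cl2, −20 to 0 °C
Reagents that add atoms: none
Why: Henry (nitroaldol) addition followed by mesylation and E1cB elimination is the standard entry to (E)-nitroalkenes; the primary silyl ether should survive both stages and no stereocentre is carried on.

**Step 2**
Reactants: 4 (E)-tert-butyl(dimethyl)[(3-nitroprop-2-en-1-yl)oxy]silane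
Product: 5 (E)-3-nitroprop-2-en-1-ol
Conditions: aq. HF, MeCN, 0 °C
Reagents that add atoms: none
Why: Cleavage of a primary TBS ether (silyl ether deprotection) is fast under these mildly acidic conditions, under which the nitroalkene should be inert.

**Step 3**
Reactants: 5 (E)-3-nitroprop-2-en-1-ol; 6 propanal
Product: 8 (3S,4S)-3-methyl-4-(nitromethyl)oxolan-2-ol (mixture of C2 epimers), via hydroxy aldehyde 7 (not isolated)
Conditions: (R)-2-[diphenyl(trimethylsilyloxy)methyl]pyrrolidine (10 mol%), PhCO2H (20 mol%), propanal (2 equiv), CH2Cl2, 0 °C
Reagents that add atoms: none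
Why: Propanal and the (R)-configured diarylprolinol silyl ether form the (E)-enamine, whose α-carbon (future C3) adds to the β-carbon of the nitroalkene (future C4) through the acyclic synclinal transition state of the enamine Michael addition, and hydrolysis of the iminium ion releases hydroxy aldehyde 7. The C5 hydroxyl of 7 then adds to the aldehyde carbon C2 in a 5-exo-trig hemiacetalization, which forms the O1–C2 bond and closes the oxolane ring. The closest known reaction type is the diarylprolinol silyl ether-catalysed Michael addition of aldehydes to nitroalkenes and its Michael/hemiacetalization domino version with hydroxy-substituted nitroalkenes. C3 is set by the catalyst, whose diphenyl(silyloxy)methyl group blocks one face of the enamine, and C4 by the synclinal approach of the nitroalkene (syn adduct, hence 3,4-cis in the ring), while the hemiacetal carbon C2 stays an epimer mixture that is defined only in step 4. The step needs syn diastereoselectivity, enantioselectivity and C–C addition in preference to oxa-Michael addition of the free hydroxyl: the acid co-catalyst and low temperature favour the enamine pathway, the (E)-geometry and unhindered β-carbon of the nitroalkene secure the syn topicity, and the hydroxyl placed 1,4 to the new aldehyde secures fast ring closure that masks the aldehyde and protects C3 from enamine-mediated epimerisation.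

**Step 4**
Reactants: 8 (3S,4S)-3-methyl-4-(nitromethyl)oxolan-2-ol; 9 1,2-dimethoxybenzene (veratrole)
Product: 10 (2S,3S,4S)-2-(3,4-dimethoxyphenyl)-3-methyl-4-(nitromethyl)oxolane
Conditions: veratrole (3 equiv), BF3·OEt2 (1.5 equiv), CH2Cl2, −40 to −10 °C
Reagents that add atoms: none
Why: BF3·OEt2 ionises the lactol to the cyclic oxocarbenium ion, which veratrole should attack para to a methoxy group (Friedel–Crafts C-arylation of a lactol) from the face opposite the cis-disposed C3 methyl and C4 nitromethyl groups, placing the aryl group trans to the methyl group; any reversible benzylic ionisation of the product can only reinforce this more stable 2,3-trans arrangement.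

**Step 5**
Reactants: 10 (2S,3S,4S)-2-(3,4-dimethoxyphenyl)-3-methyl-4-(nitromethyl)oxolane
Product: 12 (3R,4S,5S)-5-(3,4-dimethoxyphenyl)-4-methyloxolane-3-carbaldehyde, via sodium nitronate 11 (not isolated)
Conditions: NaOMe, MeOH, 0 °C; then aq. TiCl3, NH4OAc buffer (pH 5–6), 0 °C to rt
Reagents that add atoms: water, O
Why: Nef reaction in its reductive TiCl3 variant: the nitronate is reduced by trivalent titanium to the imine, which hydrolyses in the buffered medium to the aldehyde, mildly enough that the epimerisable C4 centre (cis to the methyl group) and the benzylic ether should stay intact.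

**Step 6**
Reactants: 12 (3R,4S,5S)-5-(3,4-dimethoxyphenyl)-4-methyloxolane-3-carbaldehyde; 13 (3,4-dimethoxyphenyl)magnesium bromide
Product: 14 (R)-(3,4-dimethoxyphenyl)[(3R,4S,5S)-5-(3,4-dimethoxyphenyl)-4-methyloxolan-3-yl]methanol
Conditions: MgBr2·OEt2, CH2Cl2, −78 °C; then 13 (THF solution), −78 °C; aq. NH4Cl
Reagents that add atoms: none
Why: Grignard addition to the α-chiral aldehyde under Cram-chelate control (magnesium bridging the aldehyde oxygen and ring oxygen O1), which coincides with the Felkin–Anh preference (C3 branch anti to the nucleophile), so the aryl group should attack the carbonyl face away from C3 and give the (R)-carbinol with the 1,2-anti relationship of the target.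

**Compound list**
1 | (tert-butyldimethylsilyloxy)acetaldehyde | CC(C)(C)[Si](C)(C)OCC=O | starting material
2 | nitromethane | C[N+](=O)[O-] | starting material
3 | 1-[(tert-butyldimethylsilyl)oxy]-3-nitropropan-2-ol (racemic) | CC(C)(C)[Si](C)(C)OCC(O)C[N+](=O)[O-] | intermediate
4 | (E)-tert-butyl(dimethyl)[(3-nitroprop-2-en-1-yl)oxy]silane | CC(C)(C)[Si](C)(C)OC/C=C/[N+](=O)[O-] | intermediate
5 | (E)-3-nitroprop-2-en-1-ol | OC/C=C/[N+](=O)[O-] | intermediate
6 | propanal | CCC=O | starting material
7 | (2S,3S)-3-(hydroxymethyl)-2-methyl-4-nitrobutanal | O=C[C@@H](C)[C@H](CO)C[N+](=O)[O-] | intermediate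
8 | (3S,4S)-3-methyl-4-(nitromethyl)oxolan-2-ol (C2 epimers) | OC1OC[C@H](C[N+](=O)[O-])[C@@H]1C | intermediate
9 | 1,2-dimethoxybenzene (veratrole) | COc1ccccc1OC | starting material
10 | (2S,3S,4S)-2-(3,4-dimethoxyphenyl)-3-methyl-4-(nitromethyl)oxolane | COc1ccc([C@H]2OC[C@H](C[N+](=O)[O-])[C@@H]2C)cc1OC | intermediate
11 | sodium nitronate of 10 | COc1ccc([C@H]2OC[C@H](C=[N+]([O-])[O-])[C@@H]2C)cc1OC.[Na+] | intermediate
12 | (3R,4S,5S)-5-(3,4-dimethoxyphenyl)-4-methyloxolane-3-carbaldehyde | COc1ccc([C@H]2OC[C@H](C=O)[C@@H]2C)cc1OC | intermediate
13 | (3,4-dimethoxyphenyl)magnesium bromide | COc1ccc([Mg]Br)cc1OC | starting material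
14 | (R)-(3,4-dimethoxyphenyl)[(3R,4S,5S)-5-(3,4-dimethoxyphenyl)-4-methyloxolan-3-yl]methanol | COc1ccc([C@H]2OC[C@H]([C@@H](O)c3ccc(OC)c(OC)c3)[C@@H]2C)cc1OC | target

**Step count and risks**
Total steps: 6. Longest linear sequence: 6 steps (1 → 4 → 5 → 8 → 10 → 12 → 14).

Steps most likely to fail:

Step 3. The free hydroxy nitroalkene may be lost by base-induced double-bond isomerisation or intermolecular oxa-Michael addition, and the syn ratio may erode by enamine-mediated epimerisation at C3 before ring closure. The fallback sets out from 4 and bypasses 5: the same diarylprolinol silyl ether-catalysed Michael addition of propanal 6 to the silyl-protected nitroalkene should give (2S,3S)-3-{[tert-butyl(dimethyl)silyl]oxymethyl}-2-methyl-4-nitrobutanal F1. Treating crude F1 with aq. HF in MeCN at 0 °C removes the silyl group, the liberated hydroxyl closes onto the aldehyde, and the route is rejoined at 8.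

Step 4. The benzylic C2–O1 bond of the product may re-ionise and the open cation be captured by a second veratrole (over-arylation), or the arylation may be sluggish. The fallback sets out from 8: PhSO2H and CaCl2 in CH2Cl2 should convert the lactol into (3S,4S)-3-methyl-4-(nitromethyl)-2-(phenylsulfonyl)oxolane F2. (3,4-Dimethoxyphenyl)zinc bromide F3, generated from 13 and ZnBr2 in THF, then displaces the sulfinate at room temperature through the same oxocarbenium ion, again anti to the C3 and C4 substituents and without a Lewis acid strong enough to re-ionise the product. The route is rejoined at 10.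

Step 6. Facial selectivity in the addition to the ring-bound aldehyde may be poor, giving a mixture of C7' epimers. The fallback sets out from 12: the addition of 13 is run without regard to selectivity, giving 14 together with (S)-(3,4-dimethoxyphenyl)[(3R,4S,5S)-5-(3,4-dimethoxyphenyl)-4-methyloxolan-3-yl]methanol F4. Dess–Martin periodinane (NaHCO3, CH2Cl2) oxidises the mixture to (3,4-dimethoxyphenyl)[(3R,4S,5S)-5-(3,4-dimethoxyphenyl)-4-methyloxolan-3-yl]methanone F5. Reagent-controlled Corey–Bakshi–Shibata reduction with 2-methyl-CBS-oxazaborolidine (in the antipode that leads to the target's C7' configuration) and BH3·SMe2 in THF at −20 °C, with the aryl group as the larger ketone substituent, should deliver the (R)-carbinol and return to 14.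

**Further compounds**
F1 | step 3 | (2S,3S)-3-{[tert-butyl(dimethyl)silyl]oxymethyl}-2-methyl-4-nitrobutanal | O=C[C@@H](C)[C@H](CO[Si](C)(C)C(C)(C)C)C[N+](=O)[O-]
F2 | step 4 | (3S,4S)-3-methyl-4-(nitromethyl)-2-(phenylsulfonyl)oxolane (C2 epimers) | O=S(=O)(c1ccccc1)C1OC[C@H](C[N+](=O)[O-])[C@@H]1C
F3 | step 4 | (3,4-dimethoxyphenyl)zinc bromide | COc1ccc([Zn]Br)cc1OC
F4 | step 6 | (S)-(3,4-dimethoxyphenyl)[(3R,4S,5S)-5-(3,4-dimethoxyphenyl)-4-methyloxolan-3-yl]methanol | COc1ccc([C@H]2OC[C@H]([C@H](O)c3ccc(OC)c(OC)c3)[C@@H]2C)cc1OC
F5 | step 6 | (3,4-dimethoxyphenyl)[(3R,4S,5S)-5-(3,4-dimethoxyphenyl)-4-methyloxolan-3-yl]methanone | COc1ccc([C@H]2OC[C@H](C(=O)c3ccc(OC)c(OC)c3)[C@@H]2C)cc1OC
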